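**Plan**

- Labels: ring A is the central benzene, a1 (O of dihydrobenzofuran 1), a2 (H), a3 (O of dihydrobenzofuran 2), a4 (bears C3'), a5 (bears C8H2), a6 (bears C3). Dihydrobenzofuran 1 is O–C2(4-oxyphenyl)–C3(ring B). The cycloheptane is a6–C3–ring B–C7(2,4-dioxyphenyl)–C8–a5. Dihydrobenzofuran 2 is O–C2'(2,4-dioxyphenyl)–C3'(3,5-dioxyphenyl).
- Retrosynthesis: cut the nine O–CH3 bonds, then the aryl C–O bond a3–O of dihydrobenzofuran 2, then the C2' carbinol (back to a ketone) and the a4–C3' bond (ketone α-arylation). Next cut together the C7–ring B bond of the cycloheptane and the O–C2 bond of dihydrobenzofuran 1, and last the a6–C3 bond and the stilbene C7=C8.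
- Forward: ring A is a resorcinol aldehyde, dibrominated at a4/a6 and extended at a5 to the stilbene. Arm 1 (C3–C2) is coupled at a6 and reduced, and one acid operation closes dihydrobenzofuran 1 and then the seven-membered ring. The a3 oxygen becomes a triflate, arm 2 (C3'–C2') is coupled at a4 and reduced, the last ring closes by a3–O bond formation, and demethylation ends the route.
- Enabling feature: ring A is a 5-alkylresorcinol in which each oxygen-bearing carbon (a1, a3) is ortho to a diarylmethine carbon (C3 on a6, C3' on a4). The a3 oxygen can therefore be spent as a triflate leaving group while the C2' hydroxyl, held 1,5 to a3 through C3' and a4, takes its place. The ring O–C2'–C3'–a4–a3 then closes with retention at both sp3 centres.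
- Stereochemistry: the two dihydrobenzofurans are near mirror images across the a2···a5 axis of ring A [(2R,3R) against (2'S,3'S)]. Each C3/C2 pair is set by its own transfer hydrogenation with dynamic kinetic resolution, using the two enantiomers of one Ru catalyst. C2 is then re-set trans and C7 is set by substrate control from C3/C2 in the acid cascade.

Key step: step 13

Assumption: the acid-induced closure of the cycloheptane is taken to follow the course of ε-viniferin-type stilbenes (ampelopsin B-type product, C7 aryl trans to the C3–C2 bond on the seven-membered ring), which corresponds to 7R with 2R,3R.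

**Route**

Step 1
Reactants: 1 3,5-dihydroxybenzaldehyde
Product: 2 3,5-bis(methoxymethoxy)benzaldehyde
Conditions: MOMCl, i-Pr2NEt, CH2Cl2, 0 → 25 °C
Reagents that add atoms: chloromethyl methyl ether (MOMCl), COCCl
Why: Williamson-type O-alkylation of both phenols; the MOM acetal survives base, palladium and hydride transfer and is removed by the acid that later triggers the cascade.

Step 2
Reactants: 2 3,5-bis(methoxymethoxy)benzaldehyde
Product: 3 2,6-dibromo-3,5-bis(methoxymethoxy)benzaldehyde
Conditions: NBS (2.1 equiv), MeCN, 0 → 25 °C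
Reagents that add atoms: N-bromosuccinimide, O=C1CCC(=O)N1Br
Why: electrophilic aromatic bromination; each bromine should enter ortho to the formyl group and para to one acetal oxygen (a4 and a6), as with the corresponding dimethyl ether, the position between the two oxygens being the most hindered.

Step 3
Reactants: 4 2,4-dimethoxybenzyl alcohol
Product: 5 diethyl (2,4-dimethoxybenzyl)phosphonate
Conditions: P(OEt)3, ZnI2, toluene, reflux
Reagents that add atoms: triethyl phosphite, CCOP(OCC)OCC
Why: ZnI2-mediated Michaelis–Arbuzov reaction of an electron-rich benzylic alcohol through the benzylic iodide, which avoids the unstable benzylic halide.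

Step 4
Reactants: 3 2,6-dibromo-3,5-bis(methoxymethoxy)benzaldehyde; 5 diethyl (2,4-dimethoxybenzyl)phosphonate
Product: 6 1,3-dibromo-2-[(E)-2-(2,4-dimethoxyphenyl)ethenyl]-4,6-bis(methoxymethoxy)benzene
Conditions: NaH, THF, 0 → 25 °C
Reagents that add atoms: none
Why: Horner–Wadsworth–Emmons olefination of a non-enolisable aldehyde; the semistabilised benzylphosphonate anion should give the (E)-stilbene.

Step 5
Reactants: 7 4'-methoxyacetophenone; 8 1-bromo-3,5-dimethoxybenzene
Product: 9 2-(3,5-dimethoxyphenyl)-1-(4-methoxyphenyl)ethan-1-one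
Conditions: Pd2(dba)3, Xantphos, NaOtBu, THF, 70 °C
Reagents that add atoms: none
Why: palladium-catalysed α-arylation of an aryl methyl ketone enolate; the wide-bite-angle ligand and a slight excess of ketone should stop the reaction at mono-arylation.

Step 6
Reactants: 6 dibromostilbene (1.5 equiv, excess recovered); 9 2-(3,5-dimethoxyphenyl)-1-(4-methoxyphenyl)ethan-1-one
Product: 10 2-{3-bromo-2-[(E)-2-(2,4-dimethoxyphenyl)ethenyl]-4,6-bis(methoxymethoxy)phenyl}-2-(3,5-dimethoxyphenyl)-1-(4-methoxyphenyl)ethan-1-one (racemic at C3)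
Conditions: Pd2(dba)3, P(t-Bu)3·HBF4, NaOtBu, toluene, 80 °C
Reagents that add atoms: none
Why: palladium-catalysed α-arylation of the deoxybenzoin enolate at one of the two equivalent C–Br bonds of 6 forms the a6–C3 bond; the excess of 6 and the added bulk after the first coupling should hold the reaction at mono-coupling, and C3 is formed racemic and stays labile.

Step 7
Reactants: 10 bromo ketone of arm 1
Product: 11 (1R,2R)-2-{3-bromo-2-[(E)-2-(2,4-dimethoxyphenyl)ethenyl]-4,6-bis(methoxymethoxy)phenyl}-2-(3,5-dimethoxyphenyl)-1-(4-methoxyphenyl)ethan-1-ol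
Conditions: RuCl[(R,R)-TsDPEN](p-cymene) (cat.), HCO2H/Et3N 5:2, DMF, 40 °C
Reagents that add atoms: none
Why: Proposed new method: dynamic kinetic resolution of an acyclic α,α-diaryl ketone by Noyori–Ikariya transfer hydrogenation; the C3–H lies between two aryl rings and the carbonyl, so Et3N should interconvert the enantiomers through the enol faster than the Ru–H/N–H pair delivers hydride and proton to the C=O in the six-membered outer-sphere transition state; the (R,R) catalyst should give the (R)-carbinol (aryl ketone CH/π model) and the Felkin–Anh preference (hydride anti to the bulky ring A aryl) should make the (R)-ketone the fast-reacting one, so that C3 is set as R; the closest known reaction type is the transfer-hydrogenative dynamic kinetic resolution of benzoins, 2-arylcycloalkanones and α-substituted β-keto esters.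

Step 8
Reactants: 11 (1R,2R)-alcohol of arm 1
Product: 13 tetracyclic bromophenol (2R,3R,7R; see list), via dihydrobenzofuran stilbene phenol 12 (not isolated)
Conditions: conc. HCl, MeOH/THF, 25 → 60 °C
Reagents that add atoms: none
Why: the acid cleaves both MOM acetals and ionises the 4-methoxybenzylic carbinol, whose cation should be trapped by the a1 oxygen to give the trans dihydrobenzofuran 12 (5-exo closure, reversible, C2 set by C3 under thermodynamic control); protonation of the stilbene at C8 then gives the 2,4-dimethoxybenzylic cation at C7, and Friedel–Crafts attack by ring B should close the seven-membered ring with C7 set by the C3/C2 centres.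

Step 9
Reactants: 13 tetracyclic bromophenol
Product: 14 a3 trifluoromethanesulfonate of 13
Conditions: Tf2O, pyridine, CH2Cl2, 0 °C
Reagents that add atoms: trifluoromethanesulfonic anhydride (Tf2O), O=S(=O)(OS(=O)(=O)C(F)(F)F)C(F)(F)F
Why: O-sulfonylation of the only free phenol turns the a3 oxygen of ring A into the leaving group for the later ring closure.

Step 10
Reactants: 15 2',4'-dimethoxyacetophenone; 8 1-bromo-3,5-dimethoxybenzene
Product: 16 2-(3,5-dimethoxyphenyl)-1-(2,4-dimethoxyphenyl)ethan-1-one
Conditions: Pd2(dba)3, Xantphos, NaOtBu, THF, 70 °C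
Reagents that add atoms: none
Why: the same palladium-catalysed mono-α-arylation of an aryl methyl ketone as in step 5.

Step 11
Reactants: 14 bromo triflate; 16 2-(3,5-dimethoxyphenyl)-1-(2,4-dimethoxyphenyl)ethan-1-one
Product: 17 triflate 14 in which the a4 bromine is replaced by CH(3,5-dimethoxyphenyl)–C(=O)–(2,4-dimethoxyphenyl) (mixture of C3' epimers)
Conditions: Pd2(dba)3, P(t-Bu)3·HBF4, K3PO4, toluene, 100 °C
Reagents that add atoms: none
Why: palladium-catalysed ketone α-arylation forms the a4–C3' bond; the trialkylphosphine should insert into C–Br in preference to C–OTf and the weak phosphate base should spare the triflate, while C3' is formed as a base-labile epimer pair.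

Step 12
Reactants: 17 triflate ketone of arm 2
Product: 18 (1S,2S)-1-(2,4-dimethoxyphenyl)-2-(3,5-dimethoxyphenyl)-2-(a4 carbon of triflate core)ethan-1-ol (C2' S, C3' S)
Conditions: RuCl[(S,S)-TsDPEN](p-cymene) (cat.), HCO2H/Et3N 5:2, DMF, 40 °C
Reagents that add atoms: none
Why: Proposed new method: the same dynamic kinetic resolution as in step 7 with the enantiomeric catalyst; the C3' epimers should equilibrate through the enol under Et3N, the (S,S) catalyst should deliver hydride to give the (S)-carbinol at C2', and the Felkin–Anh preference (hydride anti to the ring A aryl) should select the (S)-epimer at C3', giving the threo alcohol in which O and a4 are placed for a trans ring; catalyst control should override the remote stereocentres of the core; the closest known reaction type is the transfer-hydrogenative dynamic kinetic resolution of benzoins and 2-arylcycloalkanones.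

Step 13
Reactants: 18 (1S,2S)-alcohol triflate
Product: 19 nonamethyl ether of the target (2R,3R,7R,2'S,3'S)
Conditions: [Pd(allyl)Cl]2, RockPhos, Cs2CO3, toluene, 80 °C
Reagents that add atoms: none
Why: Zerovalent palladium inserts into the a3–OTf bond, the C2' hydroxyl binds and is deprotonated by Cs2CO3 to give a six-membered aryl palladium alkoxide (Pd, a3, a4, C3', C2', O), and C–O reductive elimination forms the a3–O bond. The closest known reaction type is the Buchwald–Hartwig-type intramolecular etherification of aryl (pseudo)halides with secondary alcohols to dihydrobenzofurans. The ring O–C2'–C3'–a4–a3 closes in a formal 5-exo sense by reductive elimination from the palladacycle, and no other ring is formed. No new stereocentre is created: C2' and C3' from step 12 are carried through with retention because no bond to either sp3 carbon is broken, so the threo alcohol maps onto the trans ring. The step needs reductive elimination to beat β-hydride elimination of the secondary benzylic alkoxide and S–O cleavage of the triflate; the bulky di-tert-butyl biaryl phosphine, the weak insoluble base and the five-membered ring geometry should secure this. The triflate is the only site on ring A open to oxidative addition.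

Step 14
Reactants: 19 nonamethyl ether
Product: 20 CNP0283541.1 (target)
Conditions: BBr3, CH2Cl2, −78 → 25 °C; then MeOH, H2O
Reagents that add atoms: none
Why: Lewis acid ether cleavage of the nine aryl methyl ethers through ArO–BBr2 and MeBr; the diarylmethine and dihydrobenzofuran centres are not broken, and any reversible ionisation at C2 or C2' should return the trans rings.

**Compound list**

1 | 3,5-dihydroxybenzaldehyde | O=Cc1cc(O)cc(O)c1 | starting material
2 | 3,5-bis(methoxymethoxy)benzaldehyde | O=Cc1cc(OCOC)cc(OCOC)c1 | intermediate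
3 | 2,6-dibromo-3,5-bis(methoxymethoxy)benzaldehyde | O=Cc1c(Br)c(OCOC)cc(OCOC)c1Br | intermediate
4 | 2,4-dimethoxybenzyl alcohol | COc1ccc(CO)c(OC)c1 | starting material
5 | diethyl (2,4-dimethoxybenzyl)phosphonate | CCOP(=O)(Cc1ccc(OC)cc1OC)OCC | intermediate
6 | 1,3-dibromo-2-[(E)-2-(2,4-dimethoxyphenyl)ethenyl]-4,6-bis(methoxymethoxy)benzene | COc1ccc(/C=C/c2c(Br)c(OCOC)cc(OCOC)c2Br)c(OC)c1 | intermediate
7 | 4'-methoxyacetophenone | CC(=O)c1ccc(OC)cc1 | starting material
8 | 1-bromo-3,5-dimethoxybenzene | COc1cc(Br)cc(OC)c1 | starting material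
9 | 2-(3,5-dimethoxyphenyl)-1-(4-methoxyphenyl)ethan-1-one | COc1ccc(C(=O)Cc2cc(OC)cc(OC)c2)cc1 | intermediate
10 | 2-{3-bromo-2-[(E)-2-(2,4-dimethoxyphenyl)ethenyl]-4,6-bis(methoxymethoxy)phenyl}-2-(3,5-dimethoxyphenyl)-1-(4-methoxyphenyl)ethan-1-one, racemic at C3 | COc1ccc(C(=O)C(c2cc(OC)cc(OC)c2)c2c(OCOC)cc(OCOC)c(Br)c2/C=C/c2ccc(OC)cc2OC)cc1 | intermediate
11 | (1R,2R)-2-{3-bromo-2-[(E)-2-(2,4-dimethoxyphenyl)ethenyl]-4,6-bis(methoxymethoxy)phenyl}-2-(3,5-dimethoxyphenyl)-1-(4-methoxyphenyl)ethan-1-ol | COc1ccc([C@H](O)[C@H](c2cc(OC)cc(OC)c2)c2c(OCOC)cc(OCOC)c(Br)c2/C=C/c2ccc(OC)cc2OC)cc1 | intermediate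
12 | (2R,3R)-5-bromo-4-[(E)-2-(2,4-dimethoxyphenyl)ethenyl]-3-(3,5-dimethoxyphenyl)-2-(4-methoxyphenyl)-2,3-dihydro-1-benzofuran-6-ol | COc1ccc([C@@H]2Oc3cc(O)c(Br)c(/C=C/c4ccc(OC)cc4OC)c3[C@H]2c2cc(OC)cc(OC)c2)cc1 | intermediate (not isolated)
13 | tetracyclic bromophenol: compound 12 in which C8 is CH2 and C7 (R, bearing the 2,4-dimethoxyphenyl group) is bonded to the ortho carbon of the 3,5-dimethoxyphenyl ring (ring B), closing the cycloheptane a6–C3–ring B–C7–C8–a5; OH on a3, Br on a4; (2R,3R,7R) | COc1ccc([C@@H]2Oc3cc(O)c(Br)c4c3[C@H]2c2cc(OC)cc(OC)c2[C@@H](c2ccc(OC)cc2OC)C4)cc1 | intermediate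
14 | a3 trifluoromethanesulfonate of 13 | COc1ccc([C@@H]2Oc3cc(OS(=O)(=O)C(F)(F)F)c(Br)c4c3[C@H]2c2cc(OC)cc(OC)c2[C@@H](c2ccc(OC)cc2OC)C4)cc1 | intermediate
15 | 2',4'-dimethoxyacetophenone | CC(=O)c1ccc(OC)cc1OC | starting material
16 | 2-(3,5-dimethoxyphenyl)-1-(2,4-dimethoxyphenyl)ethan-1-one | COc1ccc(C(=O)Cc2cc(OC)cc(OC)c2)c(OC)c1 | intermediate
17 | triflate 14 with the a4 bromine replaced by CH(3,5-dimethoxyphenyl)–C(=O)–(2,4-dimethoxyphenyl); mixture of C3' epimers | COc1ccc([C@@H]2Oc3cc(OS(=O)(=O)C(F)(F)F)c(C(C(=O)c4ccc(OC)cc4OC)c4cc(OC)cc(OC)c4)c4c3[C@H]2c2cc(OC)cc(OC)c2[C@@H](c2ccc(OC)cc2OC)C4)cc1 | intermediate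
18 | (1S,2S)-alcohol from 17: a4–C3'H(3,5-dimethoxyphenyl)–C2'H(OH)(2,4-dimethoxyphenyl) with C2' S and C3' S, a3 triflate retained | COc1ccc([C@@H]2Oc3cc(OS(=O)(=O)C(F)(F)F)c([C@H](c4cc(OC)cc(OC)c4)[C@H](O)c4ccc(OC)cc4OC)c4c3[C@H]2c2cc(OC)cc(OC)c2[C@@H](c2ccc(OC)cc2OC)C4)cc1 | intermediate
19 | nonamethyl ether of the target, (2R,3R,7R,2'S,3'S) | COc1ccc([C@@H]2Oc3cc4c(c5c3[C@H]2c2cc(OC)cc(OC)c2[C@@H](c2ccc(OC)cc2OC)C5)[C@H](c2cc(OC)cc(OC)c2)[C@@H](c2ccc(OC)cc2OC)O4)cc1 | intermediate
20 | CNP0283541.1, (2R,3R,7R,2'S,3'S) nonaphenol | Oc1ccc([C@@H]2Oc3cc4c(c5c3[C@H]2c2cc(O)cc(O)c2[C@@H](c2ccc(O)cc2O)C5)[C@H](c2cc(O)cc(O)c2)[C@@H](c2ccc(O)cc2O)O4)cc1 | target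

**Count and risks**

Total steps: 14. Longest linear sequence: 11 steps (1, 2, 4, 6, 7, 8, 9, 11, 12, 13, 14).

Steps most likely to fail:

1. Step 12 (labelled). Hydride transfer to the very hindered, electron-rich aryl ketone may be slower than catalyst decay, or the catalyst may discriminate poorly between the two C3' epimers, so the wrong C3' series is carried on. Fallback by known chemistry: set out from 17 and reduce with NaBH4 (or L-Selectride for stronger Felkin–Anh control) to the threo alcohols, which are 18 and its (1R,2R) diastereomer F1. Because the tetracyclic core is a single enantiomer, these two are diastereomers and should separate on silica. The (1R,2R) diastereomer F1 is oxidised back to 17 with Dess–Martin periodinane and recycled. The route is rejoined at 18.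

2. Step 7 (labelled). Enolisation may be slow relative to reduction, so the process becomes a plain kinetic resolution, or enantiofacial control may be low. Fallback by known chemistry: set out from 10 and reduce with NaBH4 to the alcohol as a stereoisomer mixture F2. Step 8 is then run on this mixture; the carbinol centre is erased there and C2 and C7 follow C3, so 13 should form together with its enantiomer F3. Preparative chromatography on a chiral stationary phase separates the two, and the route is rejoined at 13.

3. Step 11. Oxidative addition and C–C reductive elimination at the doubly ortho-flanked a4 carbon may be too slow, so that hydrodebromination, activation of the triflate or O-arylation of the product enolate to a benzofuran takes over. Step 6 shares this failure mode on a simpler substrate. Fallback: set out from 13, deprotonate the phenol (NaH) and exchange bromine for lithium (t-BuLi, THF, −78 °C). The lithio phenoxide is added to 1-(2,4-dimethoxyphenyl)-2-(3,5-dimethoxyphenyl)ethane-1,2-dione F4 (made from 16 by SeO2 oxidation), at the more electrophilic carbonyl next to the 3,5-dimethoxyphenyl ring, to give the tertiary α-hydroxy ketone F5. SmI2 (THF/MeOH) removes the α-hydroxyl to give the phenol ketone F6, and PhNTf2/K2CO3 triflates the phenol. The route is rejoined at 17.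

Further compounds
F1 | step 12 | (1R,2R) diastereomer of 18 (C2' R, C3' R) | COc1ccc([C@@H]2Oc3cc(OS(=O)(=O)C(F)(F)F)c([C@@H](c4cc(OC)cc(OC)c4)[C@@H](O)c4ccc(OC)cc4OC)c4c3[C@H]2c2cc(OC)cc(OC)c2[C@@H](c2ccc(OC)cc2OC)C4)cc1
F2 | step 7 | alcohol of 10 as a mixture of stereoisomers | COc1ccc(C(O)C(c2cc(OC)cc(OC)c2)c2c(OCOC)cc(OCOC)c(Br)c2/C=C/c2ccc(OC)cc2OC)cc1
F3 | step 7 | enantiomer of 13, (2S,3S,7S) | COc1ccc([C@H]2Oc3cc(O)c(Br)c4c3[C@@H]2c2cc(OC)cc(OC)c2[C@H](c2ccc(OC)cc2OC)C4)cc1
F4 | step 11 | 1-(2,4-dimethoxyphenyl)-2-(3,5-dimethoxyphenyl)ethane-1,2-dione | COc1ccc(C(=O)C(=O)c2cc(OC)cc(OC)c2)c(OC)c1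
F5 | step 11 | phenol 13 with the a4 bromine replaced by C(OH)(3,5-dimethoxyphenyl)–C(=O)–(2,4-dimethoxyphenyl) | COc1ccc([C@@H]2Oc3cc(O)c(C(O)(C(=O)c4ccc(OC)cc4OC)c4cc(OC)cc(OC)c4)c4c3[C@H]2c2cc(OC)cc(OC)c2[C@@H](c2ccc(OC)cc2OC)C4)cc1
F6 | step 11 | phenol 13 with the a4 bromine replaced by CH(3,5-dimethoxyphenyl)–C(=O)–(2,4-dimethoxyphenyl) | COc1ccc([C@@H]2Oc3cc(O)c(C(C(=O)c4ccc(OC)cc4OC)c4cc(OC)cc(OC)c4)c4c3[C@H]2c2cc(OC)cc(OC)c2[C@@H](c2ccc(OC)cc2OC)C4)cc1
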